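**Retrosynthetic overview**

1. The last bonds made are the two phenol O–H bonds freed by desilylation of the orsellinate. Before that, the pyran ring (ring A) is closed by O2–C3 bond formation, the enol oxygen on C1 adding 6-endo to the C3≡C4 alkyne.
2. The strategy rests on ring B being a 2-acyloxy-2-methyl-1,3-dione, C6(=O)–C7(CH3)(O-orsellinoyl)–C8(=O), whose two acyl arms on C7 are joined only by the C4a–C8a bond. C7 can therefore come from an acyclic acetolactate ester of fixed configuration, and ring B is closed by C4a–C8a formation (enaminone carbon C8a onto ynone carbon C4a).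
3. The acyclic enaminone–diynone is cut at C6–C5 (acyl Sonogashira coupling with an enediyne), at C8a–C1 (formamide acetal condensation) and at C7–O (asymmetric aroyloxylation of tert-butyl 2-methylacetoacetate by the diaroyl peroxide of bis-silylated orsellinic acid, itself joined from the peroxy acid and the acid chloride).
4. The enediyne comes from (E)-pent-2-en-4-yn-1-ol by Cadiot–Chodkiewicz coupling, acetylation and desilylation.
5. Ring order: the orsellinate arene is bought, ring B (carbocycle) is formed first, ring A (pyran) second.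

Key step: step 12

Remark on descriptors: the quaternary carbon is R in the acyclic intermediates and S in the cyclic ones and in the target. Only the CIP ranking of its two acyl neighbours changes on ring closure; no bond at this carbon is made or broken after step 5.

Assumption: the sense of induction in step 5 is fixed by the choice of catalyst enantiomer (both are made from tert-leucine) and is to be confirmed on the first batch. (Bromoethynyl)tri(propan-2-yl)silane is taken as a purchasable reagent.

**Route**

Step 1
Reactants: 1 orsellinic acid (2,4-dihydroxy-6-methylbenzoic acid)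
Product: 2 tert-butyldimethylsilyl 2,4-bis[(tert-butyldimethylsilyl)oxy]-6-methylbenzoate
Conditions: TBSCl (3.5 equiv), imidazole (7 equiv), DMF, rt to 40 °C
Reagents that add atoms: tert-butyldimethylsilyl chloride, CC(C)(C)[Si](C)(C)Cl
Why: Exhaustive silylation (silyl ether and silyl ester formation) with TBSCl/imidazole is standard, the hydrogen-bonded ortho phenol being driven by excess reagent and mild warming.

Step 2
Reactants: 2 tert-butyldimethylsilyl 2,4-bis[(tert-butyldimethylsilyl)oxy]-6-methylbenzoate
Product: 3 2,4-bis[(tert-butyldimethylsilyl)oxy]-6-methylbenzoyl chloride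
Conditions: (COCl)2 (1.2 equiv), DMF (cat.), CH2Cl2, 0 °C to rt
Reagents that add atoms: oxalyl chloride, O=C(Cl)C(Cl)=O
Why: Silyl esters are converted directly into acid chlorides by oxalyl chloride with catalytic DMF (Vilsmeier-type activation) under neutral conditions that leave the aryl silyl ethers in place.

Step 3
Reactants: 3 2,4-bis[(tert-butyldimethylsilyl)oxy]-6-methylbenzoyl chloride
Product: 4 2,4-bis[(tert-butyldimethylsilyl)oxy]-6-methylbenzenecarboperoxoic acid (the peroxy acid of bis-silylated orsellinic acid)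
Conditions: H2O2·urea (5 equiv), pyridine (1.05 equiv), THF/CH2Cl2, −10 °C, slow addition of 3; cold pH 4 phosphate wash, dried cold solution used at once
Reagents that add atoms: hydrogen peroxide (as its urea adduct), OO
Why: Monoacylation of hydrogen peroxide by an aroyl chloride is a standard peroxy acid synthesis; slow addition of the acid chloride to a several-fold excess of the anhydrous urea adduct should stop the reaction at the peroxy acid, and the absence of hydroxide protects the base-sensitive aryl silyl ethers.

Step 4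
Reactants: 4 2,4-bis[(tert-butyldimethylsilyl)oxy]-6-methylbenzenecarboperoxoic acid, 3 2,4-bis[(tert-butyldimethylsilyl)oxy]-6-methylbenzoyl chloride
Product: 5 bis{2,4-bis[(tert-butyldimethylsilyl)oxy]-6-methylbenzoyl} peroxide
Conditions: 4 (1.0 equiv), 3 (1.0 equiv), pyridine (1.1 equiv), CH2Cl2, −10 to 0 °C, dark; cold wash, used without storage
Reagents that add atoms: none
Why: O-Acylation of a peroxy acid by an acid chloride with pyridine is the classical two-component diacyl peroxide synthesis, one molecule of 4 and one of 3 being joined through the terminal peroxy oxygen while the low temperature holds back N-oxidation of pyridine.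

Step 5
Reactants: 6 tert-butyl 2-methyl-3-oxobutanoate (tert-butyl 2-methylacetoacetate, racemic), 5 bis{2,4-bis[(tert-butyldimethylsilyl)oxy]-6-methylbenzoyl} peroxide
Product: 7 tert-butyl (2R)-2-({2,4-bis[(tert-butyldimethylsilyl)oxy]-6-methylbenzoyl}oxy)-2-methyl-3-oxobutanoate
Conditions: N1,N1-diethyl-3,3-dimethylbutane-1,2-diamine·TfOH (20 mol%, the enantiomer that gives the R ester), 5 (1.2 equiv), BHT (10 mol%), CH2Cl2, 0 °C to rt
Reagents that add atoms: none
Why: Amine-catalysed asymmetric α-aroyloxylation of a β-keto ester: the primary amine condenses with the ketone to a secondary enamine (which erases the stereocentre of 6 and makes the reaction stereoconvergent), the protonated tertiary amine holds the peroxide by hydrogen bonding, and the enamine carbon attacks the O–O bond on one face, so the quaternary centre (future C7) is set as R by catalyst control.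

Step 6
Reactants: 7 tert-butyl (2R)-2-({2,4-bis[(tert-butyldimethylsilyl)oxy]-6-methylbenzoyl}oxy)-2-methyl-3-oxobutanoate, 8 N,N-dimethylformamide dimethyl acetal
Product: 9 tert-butyl (2R,4E)-2-({2,4-bis[(tert-butyldimethylsilyl)oxy]-6-methylbenzoyl}oxy)-5-(dimethylamino)-2-methyl-3-oxopent-4-enoate
Conditions: 8 (3 equiv), toluene, 70 °C, methanol swept out in a slow N2 stream
Reagents that add atoms: none
Why: Enaminone formation by condensation of a methyl ketone with a formamide acetal; the acetyl CH3 is the only enolisable position because the other α-carbon is quaternary, so C1 and the nitrogen are attached to the future C8a with E geometry.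

Step 7
Reactants: 9 tert-butyl (2R,4E)-2-({2,4-bis[(tert-butyldimethylsilyl)oxy]-6-methylbenzoyl}oxy)-5-(dimethylamino)-2-methyl-3-oxopent-4-enoate
Product: 10 (2R,4E)-2-({2,4-bis[(tert-butyldimethylsilyl)oxy]-6-methylbenzoyl}oxy)-5-(dimethylamino)-2-methyl-3-oxopent-4-enoic acid
Conditions: TFA/CH2Cl2 (1:4), 0 °C; toluene azeotrope, pH 4 buffer wash at 0 °C; used at once
Reagents that add atoms: none
Why: Acidolysis of the tert-butyl ester with loss of isobutene under anhydrous conditions, which the protonated vinylogous amide and the aryl silyl ethers tolerate; the β-keto acid is kept cold and not stored so that decarboxylation, already slowed by the amide-like C8 carbonyl, does not set in.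

Step 8
Reactants: 11 (2E)-pent-2-en-4-yn-1-ol, 12 (bromoethynyl)tri(propan-2-yl)silane
Product: 13 (2E)-7-[tri(propan-2-yl)silyl]hept-2-ene-4,6-diyn-1-ol
Conditions: CuCl (5 mol%), NH2OH·HCl (0.3 equiv), n-BuNH2 (30% aq.), Et2O, 0 °C
Reagents that add atoms: none
Why: Cadiot–Chodkiewicz coupling of a terminal alkyne with a bromoalkyne under monovalent copper catalysis gives the unsymmetrical diyne, the bulky silyl group suppressing homocoupling and the free alcohol and E alkene being spectators.

Step 9
Reactants: 13 (2E)-7-[tri(propan-2-yl)silyl]hept-2-ene-4,6-diyn-1-ol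
Product: 14 (2E)-7-[tri(propan-2-yl)silyl]hept-2-ene-4,6-diyn-1-yl acetate
Conditions: Ac2O, pyridine, DMAP (cat.), CH2Cl2, 0 °C to rt
Reagents that add atoms: acetic anhydride, CC(=O)OC(C)=O
Why: Nucleophile-catalysed acetylation of a primary allylic alcohol, placed after the aqueous amine step so that the acetate of the target never meets aqueous amine.

Step 10
Reactants: 14 (2E)-7-[tri(propan-2-yl)silyl]hept-2-ene-4,6-diyn-1-yl acetate
Product: 15 (2E)-hept-2-ene-4,6-diyn-1-yl acetate
Conditions: TBAF (1.05 equiv), AcOH (1.1 equiv), THF, 0 °C; kept as a cold degassed solution and used the same day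
Reagents that add atoms: none
Why: Fluoride-induced protodesilylation of an alkynylsilane, buffered with acetic acid so that the allylic acetate is kept, and the sensitive terminal 1,3-diyne is never concentrated.

Step 11
Reactants: 10 (2R,4E)-2-({2,4-bis[(tert-butyldimethylsilyl)oxy]-6-methylbenzoyl}oxy)-5-(dimethylamino)-2-methyl-3-oxopent-4-enoic acid, 15 (2E)-hept-2-ene-4,6-diyn-1-yl acetate
Product: 17 (1E,4R,10E)-12-(acetyloxy)-1-(dimethylamino)-4-methyl-3,5-dioxododeca-1,10-diene-6,8-diyn-4-yl 2,4-bis[(tert-butyldimethylsilyl)oxy]-6-methylbenzoate, via acid chloride 16 (not isolated)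
Conditions: 1-chloro-N,N,2-trimethylprop-1-en-1-amine (1.1 equiv), CH2Cl2, 0 °C, 30 min; then 15 (1.3 equiv), PdCl2(PPh3)2 (3 mol%), CuI (5 mol%), Et3N (1.2 equiv), THF, degassed, 0 °C to rt
Reagents that add atoms: 1-chloro-N,N,2-trimethylprop-1-en-1-amine, CC(C)=C(Cl)N(C)C (its chlorine is in 16 only)
Why: Neutral acid chloride formation with an α-chloroenamine (no HCl and no Vilsmeier-type electrophile that would attack the vinylogous amide) is followed by acyl Sonogashira coupling, in which zerovalent palladium formed in the flask inserts into the C–Cl bond of the hindered, non-enolisable acid chloride and the copper acetylide of the terminal diyne is transferred, so the C6–C5 bond is made while the acetate, the silyl ethers and the enaminone are spectators.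

Step 12
Reactants: 17 (1E,4R,10E)-12-(acetyloxy)-1-(dimethylamino)-4-methyl-3,5-dioxododeca-1,10-diene-6,8-diyn-4-yl 2,4-bis[(tert-butyldimethylsilyl)oxy]-6-methylbenzoate
Product: 18 (2S,6Z)-5-[(3E)-5-(acetyloxy)pent-3-en-1-yn-1-yl]-6-[(dimethylamino)methylidene]-2-methyl-1,3-dioxocyclohex-4-en-2-yl 2,4-bis[(tert-butyldimethylsilyl)oxy]-6-methylbenzoate (ring B with C1 and the C3≡C4 alkyne in place; the geometry of the push–pull exocyclic C=C is labile and without consequence)
Conditions: AcOH/toluene (1:5), 4 Å molecular sieves, 0.01 M, 40 °C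
Reagents that add atoms: none
Why: Proposed new method: the tertiary enaminone is nucleophilic at C8a (α to the C8 carbonyl, β to nitrogen) and acetic acid activates the C6 ynone by hydrogen bonding, so C8a should add to C4a in an intramolecular conjugate addition that forms the C4a–C8a bond and closes ring B in the 6-endo-dig mode; since an allenol cannot be accommodated in a six-membered ring, the acid is expected to hand the proton to C5 in the ring plane as the bond forms, and loss of the C8a proton from the iminium then regenerates a doubly conjugated vinylogous amide, which makes the closure irreversible. The closest known reaction type is the acid-promoted Michael addition of enamino carbonyl compounds to ynones (first stage of the Bohlmann–Rahtz pyridine synthesis), together with the 6-endo-dig closures of heteroatom nucleophiles onto ynones used for chromones and 4-quinolones; the intramolecular carbocyclic variant has not been shown. No stereocentre is formed, and C7 is not at risk because it bears no hydrogen and, with C1 already fixed on C8a, ring B cannot pass through a symmetric enol that would exchange C6 and C8. The step needs attack at C4a and not at the distal diyne carbon C3, which the six- against eight-membered ring size secures, and attack through carbon and not through the C8 oxygen, which is secured because oxygen closure gives a cation that cannot lose a proton and reverts. A non-chelating Brønsted acid is preferred to ZnBr2 because chelation of the C6 and C8 oxygens by one metal would turn the two arms away from each other, and high dilution suppresses intermolecular addition.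

Step 13
Reactants: 18 (2S,6Z)-5-[(3E)-5-(acetyloxy)pent-3-en-1-yn-1-yl]-6-[(dimethylamino)methylidene]-2-methyl-1,3-dioxocyclohex-4-en-2-yl 2,4-bis[(tert-butyldimethylsilyl)oxy]-6-methylbenzoate
Product: 19 (2S,6Z)-5-[(3E)-5-(acetyloxy)pent-3-en-1-yn-1-yl]-6-(hydroxymethylidene)-2-methyl-1,3-dioxocyclohex-4-en-2-yl 2,4-bis[(tert-butyldimethylsilyl)oxy]-6-methylbenzoate (enol form of the 2-formyl dione)
Conditions: 1 M aq. HCl/THF (1:4), 0 °C to rt
Reagents that add atoms: water, O
Why: Acid hydrolysis of a vinylogous amide by addition–elimination at C1 (water in, dimethylamine out as its salt) gives the strongly acidic 2-formyl-1,3-dione enol, the allylic acetate and the aryl silyl ethers surviving brief dilute acid.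

Step 14
Reactants: 19 (2S,6Z)-5-[(3E)-5-(acetyloxy)pent-3-en-1-yn-1-yl]-6-(hydroxymethylidene)-2-methyl-1,3-dioxocyclohex-4-en-2-yl 2,4-bis[(tert-butyldimethylsilyl)oxy]-6-methylbenzoate
Product: 20 (7S)-3-[(1E)-3-(acetyloxy)prop-1-en-1-yl]-7-methyl-6,8-dioxo-7,8-dihydro-6H-isochromen-7-yl 2,4-bis[(tert-butyldimethylsilyl)oxy]-6-methylbenzoate
Conditions: AuCl3 (5 mol%), CH2Cl2, rt
Reagents that add atoms: none
Why: π-Acid-catalysed 6-endo-dig cycloisomerization (intramolecular hydroalkoxylation, the closure used to make isochromene and 2-benzopyrylium rings from ortho-alkynyl aryl aldehydes): trivalent gold activates the C3≡C4 alkyne, whose C3 is also the δ-position of the C6 dienone, the C1 enol oxygen (turned towards C4a through the formyl tautomer) adds anti and protodeauration gives ring A without touching C7.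

Step 15
Reactants: 20 (7S)-3-[(1E)-3-(acetyloxy)prop-1-en-1-yl]-7-methyl-6,8-dioxo-7,8-dihydro-6H-isochromen-7-yl 2,4-bis[(tert-butyldimethylsilyl)oxy]-6-methylbenzoate
Product: 21 (7S)-3-[(1E)-3-(acetyloxy)prop-1-en-1-yl]-7-methyl-6,8-dioxo-7,8-dihydro-6H-isochromen-7-yl 2,4-dihydroxy-6-methylbenzoate (target, CNP0194405.1)
Conditions: HF·pyridine, pyridine, THF, 0 °C to rt
Reagents that add atoms: none
Why: Fluoride-mediated cleavage of the two aryl silyl ethers under pyridine-buffered, amine-nucleophile-free conditions should free the phenols without opening the pyran ring, cleaving the allylic acetate or the hindered C7 ester.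

**Compound list**

1 | orsellinic acid (2,4-dihydroxy-6-methylbenzoic acid) | Cc1cc(O)cc(O)c1C(=O)O | starting material
2 | tert-butyldimethylsilyl 2,4-bis[(tert-butyldimethylsilyl)oxy]-6-methylbenzoate | Cc1cc(O[Si](C)(C)C(C)(C)C)cc(O[Si](C)(C)C(C)(C)C)c1C(=O)O[Si](C)(C)C(C)(C)C | intermediate
3 | 2,4-bis[(tert-butyldimethylsilyl)oxy]-6-methylbenzoyl chloride | Cc1cc(O[Si](C)(C)C(C)(C)C)cc(O[Si](C)(C)C(C)(C)C)c1C(Cl)=O | intermediate
4 | 2,4-bis[(tert-butyldimethylsilyl)oxy]-6-methylbenzenecarboperoxoic acid | Cc1cc(O[Si](C)(C)C(C)(C)C)cc(O[Si](C)(C)C(C)(C)C)c1C(=O)OO | intermediate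
5 | bis{2,4-bis[(tert-butyldimethylsilyl)oxy]-6-methylbenzoyl} peroxide | Cc1cc(O[Si](C)(C)C(C)(C)C)cc(O[Si](C)(C)C(C)(C)C)c1C(=O)OOC(=O)c1c(C)cc(O[Si](C)(C)C(C)(C)C)cc1O[Si](C)(C)C(C)(C)C | intermediate
6 | tert-butyl 2-methyl-3-oxobutanoate (racemic) | CC(=O)C(C)C(=O)OC(C)(C)C | starting material
7 | tert-butyl (2R)-2-({2,4-bis[(tert-butyldimethylsilyl)oxy]-6-methylbenzoyl}oxy)-2-methyl-3-oxobutanoate | CC(C)(C)OC(=O)[C@](C)(OC(=O)c1c(C)cc(O[Si](C)(C)C(C)(C)C)cc1O[Si](C)(C)C(C)(C)C)C(C)=O | intermediate
8 | N,N-dimethylformamide dimethyl acetal | COC(OC)N(C)C | starting material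
9 | tert-butyl (2R,4E)-2-({2,4-bis[(tert-butyldimethylsilyl)oxy]-6-methylbenzoyl}oxy)-5-(dimethylamino)-2-methyl-3-oxopent-4-enoate | CC(C)(C)OC(=O)[C@](C)(OC(=O)c1c(C)cc(O[Si](C)(C)C(C)(C)C)cc1O[Si](C)(C)C(C)(C)C)C(=O)/C=C/N(C)C | intermediate
10 | (2R,4E)-2-({2,4-bis[(tert-butyldimethylsilyl)oxy]-6-methylbenzoyl}oxy)-5-(dimethylamino)-2-methyl-3-oxopent-4-enoic acid | OC(=O)[C@](C)(OC(=O)c1c(C)cc(O[Si](C)(C)C(C)(C)C)cc1O[Si](C)(C)C(C)(C)C)C(=O)/C=C/N(C)C | intermediate
11 | (2E)-pent-2-en-4-yn-1-ol | C#C/C=C/CO | starting material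
12 | (bromoethynyl)tri(propan-2-yl)silane | CC(C)[Si](C#CBr)(C(C)C)C(C)C | starting material
13 | (2E)-7-[tri(propan-2-yl)silyl]hept-2-ene-4,6-diyn-1-ol | OC/C=C/C#CC#C[Si](C(C)C)(C(C)C)C(C)C | intermediate
14 | (2E)-7-[tri(propan-2-yl)silyl]hept-2-ene-4,6-diyn-1-yl acetate | CC(=O)OC/C=C/C#CC#C[Si](C(C)C)(C(C)C)C(C)C | intermediate
15 | (2E)-hept-2-ene-4,6-diyn-1-yl acetate | CC(=O)OC/C=C/C#CC#C | intermediate
16 | (2R,4E)-2-({2,4-bis[(tert-butyldimethylsilyl)oxy]-6-methylbenzoyl}oxy)-5-(dimethylamino)-2-methyl-3-oxopent-4-enoyl chloride (not isolated) | ClC(=O)[C@](C)(OC(=O)c1c(C)cc(O[Si](C)(C)C(C)(C)C)cc1O[Si](C)(C)C(C)(C)C)C(=O)/C=C/N(C)C | intermediate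
17 | (1E,4R,10E)-12-(acetyloxy)-1-(dimethylamino)-4-methyl-3,5-dioxododeca-1,10-diene-6,8-diyn-4-yl 2,4-bis[(tert-butyldimethylsilyl)oxy]-6-methylbenzoate | CC(=O)OC/C=C/C#CC#CC(=O)[C@](C)(OC(=O)c1c(C)cc(O[Si](C)(C)C(C)(C)C)cc1O[Si](C)(C)C(C)(C)C)C(=O)/C=C/N(C)C | intermediate
18 | (2S,6Z)-5-[(3E)-5-(acetyloxy)pent-3-en-1-yn-1-yl]-6-[(dimethylamino)methylidene]-2-methyl-1,3-dioxocyclohex-4-en-2-yl 2,4-bis[(tert-butyldimethylsilyl)oxy]-6-methylbenzoate | CC(=O)OC/C=C/C#CC1=CC(=O)[C@](C)(OC(=O)c2c(C)cc(O[Si](C)(C)C(C)(C)C)cc2O[Si](C)(C)C(C)(C)C)C(=O)/C1=C\N(C)C | intermediate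
19 | (2S,6Z)-5-[(3E)-5-(acetyloxy)pent-3-en-1-yn-1-yl]-6-(hydroxymethylidene)-2-methyl-1,3-dioxocyclohex-4-en-2-yl 2,4-bis[(tert-butyldimethylsilyl)oxy]-6-methylbenzoate | CC(=O)OC/C=C/C#CC1=CC(=O)[C@](C)(OC(=O)c2c(C)cc(O[Si](C)(C)C(C)(C)C)cc2O[Si](C)(C)C(C)(C)C)C(=O)/C1=C\O | intermediate
20 | (7S)-3-[(1E)-3-(acetyloxy)prop-1-en-1-yl]-7-methyl-6,8-dioxo-7,8-dihydro-6H-isochromen-7-yl 2,4-bis[(tert-butyldimethylsilyl)oxy]-6-methylbenzoate | CC(=O)OC/C=C/C1=CC2=CC(=O)[C@](C)(OC(=O)c3c(C)cc(O[Si](C)(C)C(C)(C)C)cc3O[Si](C)(C)C(C)(C)C)C(=O)C2=CO1 | intermediate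
21 | (7S)-3-[(1E)-3-(acetyloxy)prop-1-en-1-yl]-7-methyl-6,8-dioxo-7,8-dihydro-6H-isochromen-7-yl 2,4-dihydroxy-6-methylbenzoate | CC(=O)OC/C=C/C1=CC2=CC(=O)[C@](C)(OC(=O)c3c(C)cc(O)cc3O)C(=O)C2=CO1 | target

**Step count**

Total: 15 steps. Longest linear sequence: 12 steps (steps 1 to 7 and 11 to 15, from orsellinic acid); the enediyne branch (steps 8 to 10) joins at step 11.

**Steps most likely to fail**

1. Step 12 (the step with the proposed method). The in-plane attack of C8a on the alkyne may be slower than intermolecular Michael addition, which would give oligomers. Closure through the C8 oxygen followed by hydrolysis on work-up may also drain the material. The fallback uses known chemistry and takes ring B from an arene by oxidative dearomatization instead of closing it from the chain. It sets out from alcohol 11 and acid chloride 3 and comes back at 20. Alcohol 11 is acetylated (Ac2O, pyridine) to (2E)-pent-2-en-4-yn-1-yl acetate F1. Sonogashira coupling (PdCl2(PPh3)2, CuI, Et3N, DMF, 50 °C) of F1 with 6-bromo-2,4-dihydroxy-3-methylbenzaldehyde F2 gives the ortho-alkynyl benzaldehyde 6-[(3E)-5-(acetyloxy)pent-3-en-1-yn-1-yl]-2,4-dihydroxy-3-methylbenzaldehyde F3. F2 is itself made by Vilsmeier–Haack formylation of 5-bromo-2-methylbenzene-1,3-diol with POCl3/DMF. Copper-mediated enantioselective oxidative dearomatization at C7 follows: [Cu(CH3CN)4]PF6 with the sparteine enantiomer that leads to the 7S series, O2, i-Pr2NEt, DMAP, CH2Cl2, −78 to −10 °C. Cycloisomerization in phosphate buffer (KH2PO4/K2HPO4, aqueous CH3CN) then gives (7S)-3-[(1E)-3-(acetyloxy)prop-1-en-1-yl]-7-hydroxy-7-methyl-6H-isochromene-6,8(7H)-dione F4. Acylation of its tertiary alcohol with 3 (Et3N, DMAP, CH2Cl2, 0 °C to rt) gives 20, which goes on to step 15.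

2. Step 11. The chlorinating agent or the acid chloride may attack the nucleophilic enaminone, and acid 10 may decarboxylate before it is activated. The fallback replaces the acid chloride by a thioester and C–Cl insertion by C–S insertion. It sets out from 10 and comes back at 17. Acid 10 is coupled with ethanethiol (EDC·HCl, DMAP cat., CH2Cl2, −20 to 0 °C) to S-ethyl (2R,4E)-2-({2,4-bis[(tert-butyldimethylsilyl)oxy]-6-methylbenzoyl}oxy)-5-(dimethylamino)-2-methyl-3-oxopent-4-enethioate F5. Palladium/copper-mediated coupling of this thioester with diyne 15 then gives 17: PdCl2(dppf) (dppf = 1,1′-bis(diphenylphosphino)ferrocene), tri(2-furyl)phosphine, CuI (1.7 equiv), Et3N, DMF, 50 °C. No chlorinating agent is used at any point. If 17 already closes to 18 under these conditions, the material is simply carried into step 13.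

3. Step 5. Oxygen transfer from the hindered, electron-rich peroxide may be slow, so that peroxide decomposition or an unselective background reaction erodes the facial selectivity. The fallback forms the C7–O bond by hydroxylation and O-acylation instead of aroyloxy transfer, so that no peroxide is needed. It sets out from 6 and 3 and comes back at 7. Keto ester 6 is hydroxylated enantioselectively to tert-butyl (2R)-2-hydroxy-2-methyl-3-oxobutanoate F6. The conditions are TiCl2(TADDOLato)(CH3CN)2 (5 mol%, tetravalent titanium, TADDOL being a 2,2-dimethyl-α,α,α′,α′-tetraaryl-1,3-dioxolane-4,5-dimethanol) with 3-(4-nitrophenyl)-2-(phenylsulfonyl)oxaziridine in CH2Cl2 at rt. The tertiary alcohol is acylated at once with 3 (Et3N, DMAP, CH2Cl2, 0 °C) to give 7. It is kept cold and base contact is kept short so that the tertiary ketol does not racemise by acyl migration.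

**Further compounds**

F1 | step 12 | (2E)-pent-2-en-4-yn-1-yl acetate | CC(=O)OC/C=C/C#C
F2 | step 12 | 6-bromo-2,4-dihydroxy-3-methylbenzaldehyde | Cc1c(O)cc(Br)c(C=O)c1O
F3 | step 12 | 6-[(3E)-5-(acetyloxy)pent-3-en-1-yn-1-yl]-2,4-dihydroxy-3-methylbenzaldehyde | CC(=O)OC/C=C/C#Cc1cc(O)c(C)c(O)c1C=O
F4 | step 12 | (7S)-3-[(1E)-3-(acetyloxy)prop-1-en-1-yl]-7-hydroxy-7-methyl-6H-isochromene-6,8(7H)-dione | CC(=O)OC/C=C/C1=CC2=CC(=O)[C@](C)(O)C(=O)C2=CO1
F5 | step 11 | S-ethyl (2R,4E)-2-({2,4-bis[(tert-butyldimethylsilyl)oxy]-6-methylbenzoyl}oxy)-5-(dimethylamino)-2-methyl-3-oxopent-4-enethioate | CCSC(=O)[C@](C)(OC(=O)c1c(C)cc(O[Si](C)(C)C(C)(C)C)cc1O[Si](C)(C)C(C)(C)C)C(=O)/C=C/N(C)C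
F6 | step 5 | tert-butyl (2R)-2-hydroxy-2-methyl-3-oxobutanoate | CC(C)(C)OC(=O)[C@](C)(O)C(C)=O
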